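Time spent at 80 °C is the clock I read these flasks by, and what I read on it is how much side product stands beside the links.

| flask | first end groups | second end groups | third end groups | temperature | remark | time |
|---|---|---|---|---|---|---|
| south-west | 0.020 M | 0.0204 M | 2 mM | 80 °C | run made earlier |  |
| west | 0.020 M | 0.041 M | 2 mM | 80 °C | run made earlier |  |
| grey | 0.020 M | 0.0204 M | 2.00 mM | 80 °C | everything together at the start | 3.0 d |
| violet | 0.020 M (fed, over 30 h) | 0.0204 M | 2.00 mM | 80 °C | all else is in the flask from the start; the feed brings no volume worth counting | 3.0 d |
| blue | 0.020 M (fed, over 30 h) | 0.0204 M | 2.00 mM |  | the addition at 60 °C, then warmed to 80 °C; the feed brings no volume worth counting | 3.0 d |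
| red | 0.020 M | 0.0204 M | 2.00 mM (fed, over 30 h) | 80 °C | all else is in the flask from the start; the feed brings no volume worth counting | 3.0 d |

- south-west (time / d: links / %, side product / %, first end groups / %): 0.250: 16.2, 2.1, 80.9; 0.417: 20.3, 0.9, 70.0; 0.833: 29.2, 6.0, 51.8; 1.67: 38.7, 12.3, 32.6; 3.00: 43.4, 21.4, 15.2
- west (time / h: links / %, side product / %, first end groups / %): 1.33: 8.2, 0.6, 91.1; 3.00: 15.0, 0, 78.5; 4.00: 20.1, 1.4, 74.8; 6.00: 25.8, 0, 67.3; 8.00: 31.5, 1.6, 59.8

(readings scatter by 1 percentage point)

* the flask that comes out highest in share of links in links plus side product, or "all alike" when all lie within 1.5 percentage points (grey / violet / blue / red / all alike)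
* share of links in links plus side product at the end, grey
* share of links in links plus side product at the end, violet
* share of links in links plus side product at the end, blue
* share of links in links plus side product at the end, red

- in percentages every species weighs as the first end groups in it: one side product counts as two
- the earlier runs do not show what temperature does; that part of a forecast is a guess
- a reading or a percentage of links counts all its forms, free or not

1. With the main step by itself, first end groups and second end groups give links and nothing else, so the share asked for stays whole.

2. I add links with first end groups giving side product. First end groups stand in both paces and cancel, so in my reckoning, at steady second end groups and with the links lost to side product set aside, side product goes as links squared, a line of slope two in logarithms. I therefore keep the side index, side product over links squared, both as fractions of the first end groups charged (a selectivity factor over second end groups) 0.821, read in the south-west run at 1.67 d, or −0.0857 in powers of ten. The share is then one over one plus the index times links.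

3. Second end groups move the index. At like links, the west run at 8.00 h reads 0.161 and the south-west run at 0.833 d reads 0.704. That is 0.640 in powers of ten against 0.303 for second end groups, so the index falls with their power 2.11, a loose reading, since the west side product of 1.6% carries a scatter of 1 percentage point.

4. Grey repeats the south-west recipe, so I take 67.0% for it. Since first end groups cancel from the index in my reckoning, I put violet beside grey, and red doses third end groups, whose part is untested, so I put red beside grey too.

5. Blue has 42.0 h warm after its addition, about the 1.67 d of that reading. If its cold stage does little, which is a guess, blue comes to 75.9%, higher than grey, and I commit to blue.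

The forecast names violet, with grey 67%, violet 76%, blue 74% and red 68%, on the ground “If both steps are first order in first end groups, selectivity follows the time-integral of first end groups”, and my reckoning parts from it on violet.

The flask gives blue, with grey 68.0%, violet 70.0%, blue 74.6% and red 68.1%. At 1.25 d blue holds 6.10% links and 0.0846% side product. The side index of 0.821 on the 39.6% links of blue at 3.00 d gives 75.5%.

    first end groups + second end groups → links (k = 1.50 L mol⁻¹ h⁻¹, Ea = 93.0 kJ mol⁻¹)
    second end groups + third end groups → links of the second sort (k = 0.220 L mol⁻¹ h⁻¹, Ea = 92.0 kJ mol⁻¹)
    second end groups + links ⇌ idle adduct, settled at all times (K = 60.0 L mol⁻¹, ΔH = −42.0 kJ mol⁻¹)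
    2 first end groups → self-condensation product (k = 0.320 L mol⁻¹ h⁻¹, Ea = 86.0 kJ mol⁻¹)
    first end groups + links → side product (k = 0.980 L mol⁻¹ h⁻¹, Ea = 84.0 kJ mol⁻¹)
    (constants at 80 °C)

The neighbour of blue charged with 0.035 M of second end groups has its index scaled to 0.263, which on its 59.8% links gives 86.4%. The computed share is 83.9%.

The runs come from a simulation for substances that don't exist; noise was put on by code.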